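The runs were generated by integration on assumed constants, noise included.

Molar, not per cent, was the unit the meeting took for the free monomer when it sat down to judge the new flask from the earlier runs.

| flask | free monomer | initiator | remark | time |
|---|---|---|---|---|
| noon | 0.020 M | 1 mol% | run made earlier |  |
| autumn | 0.020 M | 1.6 mol% | run made earlier |  |
| midnight | 0.010 M | 0.74 mol% | run made earlier |  |
| flask | 0.020 M | 0.74 mol% |  | 10 d |

| run | time / d | monomer in chains / % | free monomer / % |
|---|---|---|---|
| noon | 0.333 | 33 | 67 |
| noon | 0.833 | 50 | 52 |
| noon | 1.67 | 56 | 45 |
| noon | 2.50 | 54 | 45 |
| noon | 4.00 | 54 | 42 |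
| noon | 5.00 | 56 | 43 |
| noon | 6.00 | 55 | 46 |
| autumn | 0.833 | 52 | 46 |
| autumn | 1.67 | 52 | 47 |
| autumn | 2.50 | 54 | 46 |
| autumn | 3.00 | 53 | 46 |
| autumn | 4.00 | 53 | 45 |
| autumn | 5.00 | 51 | 45 |
| autumn | 6.00 | 51 | 48 |
| midnight | 1.25 | 6 | 95 |
| midnight | 2.50 | 12 | 94 |
| midnight | 4.00 | 7 | 93 |
| midnight | 5.00 | 6 | 94 |
| midnight | 6.00 | 9 | 91 |

(standard deviation of a reading: 1.5 percentage points)

* whether the average number of monomer units in a chain (chains begun, living or dead) reaches 60 by 10 d (no / yes)
* average number of monomer units in a chain (chains begun, living or dead) at 10 d

- the average divides the monomer in chains by the number of chains begun, living and dead together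
- what was read earlier has a scatter of 1.5 percentage points, one standard deviation
- the earlier runs do not show the number of chains; that part of a forecast is a guess

The first speaker read the plateaus in molar: the autumn run, at 1.6 mol% initiator, gave a reading of 0.00920 M free monomer, and the midnight run, at 0.74 mol%, a reading of 0.00930 M. She proposed to carry the autumn reading as M_e, the free monomer concentration at which monomer stops entering chains on balance, 0.00920 M (the equilibrium monomer concentration).

The second speaker noted that the noon run read flat within the scatter from 1.67 d, and the flask has longer than that, 10 d. The minute-taker's own reckoning took one chain per initiator, so that the length is the charge less M_e, over the initiator charged: 73.0 for this flask. On that count a length of 60 needs 44.4% of the charge in chains, and the plateau reading leaves more than that, 54.0%. The third speaker warned that the chain count is a guess.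

The forecast said yes, with 74 (range 67 to 100), above the reckoning, and held that “This plateau doesn't depend on initiator level”.

The flask answers yes, with 70.1 at 10 d, having passed 60 at 0.758 d.

    monomer in chains + living end → free monomer + living end, rate k1*[living end] as long as [monomer in chains] is above zero (k = 0.110 min⁻¹)
    2 free monomer → self-condensation product (k = 1.70 × 10⁻⁴ M⁻¹ min⁻¹)
    free monomer + initiator → living end + monomer in chains (k = 0.430 M⁻¹ min⁻¹)
    free monomer + living end → monomer in chains + living end, rate k4*[living end]*[free monomer] (k = 12.0 M⁻¹ min⁻¹)

At 4.82 d in this flask, free monomer goes into chains 570 times as fast as into self-condensation product, while monomer in chains is made and used up at a ratio of 0.998. Taking M_e and the self-condensation product from the charge of this flask gives 69.8 at 10.0 d, and with 20.8% of that product at 100 d the same reckoning gives 44.9, below 60, when this flask holds 33.5% monomer in chains.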